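## Analysis of the target

Germacrane numbering is used. Reading the SMILES from left to right, the atoms are C13, C11, C12, O, C6, C5, C4 (bearing C15), C3, C2, C1, C10 (bearing C14), C9, C8, C7.

- **Ring system.** The core is the ten-membered carbocycle C1–C10. An oxygen spans C3 and C10, which gives the 3(2H)-furanone ring O/C10/C1/C2/C3 and an 11-oxabicyclo[6.2.1]undecane. The carbocycle is fused at C6–C7 to an α-methylene-γ-butyrolactone.
- **Configuration.** The SMILES reads as 4Z,6S,7R,8R,10R. O-6, C-11, O-8 and C-14 lie on one face, called the lower face below. H-6, H-7, H-8 and the oxygen bridge lie on the upper face. The lactone is therefore cis-fused and C6/C7/C8 form an all-cis triad.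
- **Alkene geometry.** C4=C5 has C3 and C6 cis, whereas C2=C3 is trans within the ten-membered ring.
- **C10.** It is quaternary and is insulated from the triad by the C9 methylene, so it is the hardest centre to relay.
- **Sensitive groups.** These are the exo-methylene lactone, the cross-conjugated furanone dienone, the oxygen leaving groups β to C8 (O-6 and the bridge oxygen), and the primary allylic alcohol.
- **Medium ring.** Direct closure of a ten-membered ring with five sp2 carbons and two fused or bridging rings is entropically and enthalpically poor.
- **Feature that is exploited.** C3 and C8 both carry oxygen and are 1,6-related both ways round the ring. A C3–C8 bond would turn the macrocycle into a cis-decalin. Its ring C3–C8 (C15 on C4, C11–C13 on C7) is the skeleton of 1. Its other ring, C3/C2/C1/C10/C9/C8, is a plain cyclohexene.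
- **Second feature.** The C1/C10 oxygen pattern is that of a 1,10-epoxide opened by O-3, as is presumed in the biosynthesis.

Assumption: the given SMILES is taken literally (cis-lactone, 6S), and commercial 1 is taken as enantiopure.

## Retrosynthetic reasoning

**17 ⇒ 16 ⇒ 15.** Only C–H bonds are cut: C15–H, then the two C12–H bonds. Until the end the lactone is carried as the cyclic allylic ether of 15, which is inert to enolates, organomagnesium reagents and hydrides. The Michael acceptor and the primary alcohol therefore appear only in the last two steps.

**15 ⇒ 14 ⇒ 13.** The ester C–O bond and the C8–H bond are cut back to the C8 ketone of 13. This ketone is not an extra burden, because it is one of the two carbonyl groups that the key step sets free.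

**13 ⇒ 12 ⇒ 11 ⇒ 10 (key disconnection).** The O3–C10 bond is cut back to a 1,10-epoxide and a C3 ketone (11). C3 and C8 are then reconnected as a ring-fusion glycol (10).
- What is gained: the ten-membered ring is never closed. It is released from a cis-decalin by cleaving the central bond.
- C4=C5 keeps the cis geometry it had in a six-membered ring.
- C10 is fixed on a rigid bicycle and is carried over by inversion.
- The forward reaction must cleave only the glycol, and then let the C3 carbonyl oxygen, and not any other nucleophile, open the epoxide at its tertiary carbon.

**10 ⇒ 9 ⇒ 8.** The epoxide is removed, and C1=C10 is cut by retro-metathesis into an allyl group on C3 and a methallyl group on C8. Closing a cyclohexene is the easiest ring closure available, and the convex face of 9 is the face that the epoxide needs.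

**8 ⇒ 7 ⇒ 6 ⇒ 4.** C8–C9 and C2–C3 are cut. Two carbonyl additions onto neighbouring carbons of the original ring deliver the remaining five skeletal carbons (seven added, two lost in the metathesis). Both nucleophiles must enter from the upper face, so that the glycol is cis.

**4 ⇒ 3.** The C8–O bond is cut (α′-hydroxylation of the enone).

**3 ⇒ 2 ⇒ 1.** The C6–O bond is cut back to a C–H bond that lies 1,5 to the C12 oxygen, and C12–O back to a methyl C–H. C7 of 1 is the only stereocentre that is bought. C6, C10 and C8 are relayed from it in that order.

## Alternatives that were turned down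

**Alternative 1:** The textbook cut is C6–C7 together with the lactone C–O bond. The forward key step is an intramolecular Barbier-type allylation of the seco aldehyde–allyl bromide A1, followed by lactonisation.
- It closes the strained ten-membered ring directly under high dilution.
- In that same event it must deliver the less favoured cis-lactone and the all-cis C6/C7/C8 array from a single resident centre (C8).
- C10 cannot be relayed at all and needs its own asymmetric synthesis.
- The (Z)-enal of A1 can isomerise, and its β-acyloxy acrylate can eliminate.
- Two chiral fragments and their union cost more steps than the whole decalin.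

**Alternative 2:** The cut is C4=C5, by ring-closing metathesis of the diene A2. A sulfone extrusion at the same bond would be the equivalent.
- One partner is a 1,1-disubstituted, electron-poor olefin conjugated to the furanone.
- The product is a trisubstituted alkene in a strained ring.
- The exo-methylene lactone competes for the carbene, so oligomers and the wrong geometry are likely.
- All four stereocentres would have to be in place beforehand, so the key step sets none of them.

**Alternative 3:** The C3–C8 bond is broken and C1–C10 is formed in one pericyclic event, an anionic oxy-Cope rearrangement of the vinyl/propynyl glycol A3 to the cyclodecadienedione A4. This route is shorter.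
- C10 then arises in a reversible oxa-Michael addition inside a flexible ring, with no element that controls it.
- The bis-enolate invites transannular aldol closure to a hydroazulene.
- C1 still has to be raised from CH2 to C=O.
- Tying O-3 to C10 beforehand (dihydrofuran A5) would transfer chirality. However, the bond to be broken then lies in the nodal plane of the ring alkene, so the [3,3] overlap is lost.

Key step: step 9

## Route

**Step 1**
Reactants: 1 (S)-(+)-carvone
Product: 2 (S)-10-hydroxycarvone, in which the isopropenyl CH3 has become CH2OH (C12)
Conditions: SeO2 (0.3 equiv), tBuOOH, CH2Cl2, 0 to 23 °C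
Reagents that add atoms: tert-butyl hydroperoxide CC(C)(C)OO
Why: Riley allylic hydroxylation (ene reaction, then [2,3]-shift); the electron-rich 1,1-disubstituted alkene reacts and the enone alkene does not, and C7 is untouched.

**Step 2**
Reactants: 2 (S)-10-hydroxycarvone
Product: 3 6,12-ether enone, a 3-methylenetetrahydrofuran cis-fused at C6–C7 with O-6 and C-11 on the lower face
Conditions: PhI(OAc)2, I2, cyclohexane–CH2Cl2, visible light, 23 °C
Reagents that add atoms: none
Why: Suárez hypoiodite reaction: the C12 alkoxy radical abstracts H-6 through a six-membered transition state, since this allylic C–H is weaker and better polarity-matched than the equally near α-keto C8–H. The hydroxyl then displaces the allylic iodide, and the three-atom tether on C7 closes on its own face, which sets C6 cis to C7.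

**Step 3**
Reactants: 3 6,12-ether enone
Product: 4 8-trimethylsilyloxy enone with the OSiMe3 group on the upper face
Conditions: LiN(iPr)2, THF, −78 °C; 2-(phenylsulfonyl)-3-phenyloxaziridine; then Me3SiCl, −78 to 0 °C
Reagents that add atoms: 2-(phenylsulfonyl)-3-phenyloxaziridine O=S(=O)(c1ccccc1)N1OC1c1ccccc1; chlorotrimethylsilane C[Si](C)(C)Cl
Why: Davis hydroxylation of the kinetic α′-enolate from the convex upper face of the cis-fused bicycle. The silyl trap prevents chelation in step 4, and this C8 centre is temporary.

**Step 4**
Reactants: 4 8-trimethylsilyloxy enone
Product: 6 3-allyl-3,8-diol (allyl upper, 3-OH lower, 8-OH upper), via allyl carbinol silyl ether 5 (not isolated)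
Conditions: allylMgBr, Et2O–THF, −78 °C; then K2CO3 (cat.), MeOH, 0 °C
Reagents that add atoms: allylmagnesium bromide C=CC[Mg]Br
Why: Grignard 1,2-addition to the cyclohexenone by axial attack on the upper face in the conformer with C-11 equatorial; lower-face axial attack would need C-11 axial and 1,3-diaxial to the nucleophile. Methanolysis then removes the labile silyl ether.

**Step 5**
Reactants: 6 3-allyl-3,8-diol
Product: 7 3-allyl-3-hydroxy-8-ketone
Conditions: nPr4N[RuO4] (5 mol %), N-methylmorpholine N-oxide, 4 Å molecular sieves, CH2Cl2, 0 °C
Reagents that add atoms: none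
Why: Ley–Griffith oxidation takes the only secondary alcohol under neutral conditions, which spares the acid-labile tertiary allylic alcohol and avoids epimerisation at C7 and β-elimination of O-6.

**Step 6**
Reactants: 7 3-allyl-3-hydroxy-8-ketone
Product: 8 3-allyl-8-methallyl cis-3,8-diol (both carbon chains upper, both OH lower)
Conditions: methallylMgCl (3 equiv), THF, −78 °C
Reagents that add atoms: methallylmagnesium chloride CC(=C)C[Mg]Cl
Why: Grignard addition anti to the neighbouring C-11: upper-face axial attack meets only H-6, whereas lower-face attack is 1,3-diaxial to O-6. The fast allylic reagent adds before enolisation, α-ketol shift or E1cB can occur.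

**Step 7**
Reactants: 8 3-allyl-8-methallyl cis-3,8-diol
Product: 9 cis-decalin-3,8-diol with a C1=C10 trisubstituted alkene in the new ring
Conditions: second-generation Grubbs catalyst RuCl2(=CHPh)(PCy3)(H2IMes) (3 mol %), CH2Cl2, 40 °C
Reagents that add atoms: none
Why: Ring-closing metathesis of two cis-disposed chains to a cyclohexene; the exocyclic methylene and C4=C5 are hindered and can only form strained rings.

**Step 8**
Reactants: 9 cis-decalin-3,8-diol
Product: 10 1,10-epoxide with the epoxide oxygen on the lower (convex) face, cis to both hydroxyls, and C14 on the upper face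
Conditions: mCPBA, pH 7 phosphate buffer, CH2Cl2, −20 °C
Reagents that add atoms: 3-chloroperbenzoic acid O=C(OO)c1cccc(Cl)c1
Why: Prilezhaev epoxidation of the most nucleophilic alkene; C4=C5 carries two allylic oxygens and C11=C13 is only disubstituted with an allylic oxygen. Attack comes from the convex face of the cis-decalin, reinforced by hydrogen bonding to the homoallylic hydroxyls, and this fixes the configuration from which C10 is derived.

**Step 9**
Reactants: 10 1,10-epoxy cis-decalin-3,8-diol
Product: 12 bridged 1-hydroxy-2,3-dihydrofuran 8-ketone (ten-membered ring, O-3/C10 bridge on the upper face, C14 lower, 1-OH lower), via epoxy diketone 11 (not isolated)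
Conditions: Pb(OAc)4, CH2Cl2, −20 °C; then BF3·OEt2 (20 mol %), −78 °C; Et3N quench
Reagents that add atoms: none
Why: Criegee glycol fission: the cis ring-fusion diol forms a cyclic plumbate and the shared C3–C8 bond breaks, so the ten-membered carbocycle is released, not closed, with C3 and C8 as ketones and C4=C5 still cis. The closest known reaction is the fission of 9,10-decalindiols to cyclodecane-1,6-diones, and epoxide, ether and alkenes are inert to the reagent. The Lewis acid then polarises the epoxide towards its tertiary carbon C10, and the C3 carbonyl oxygen, 1,5 to C10, attacks it from the rear in a 5-endo-tet closure with much SN1 character, the known acid cyclisation of epoxy ketones to dihydrofurans. Loss of H-2 from the oxocarbenium ion gives the enol ether. C10 is set by inversion of the epoxide centre fixed in step 8, so the bridge oxygen arrives on the upper face and C14 swings to the lower face. C1 keeps the epoxide oxygen and is erased in step 10. The C8 carbonyl is also 1,5 to an epoxide carbon, but only to the secondary C1, so the charge distribution selects O-3/C10. Low temperature and the absence of base suppress enolisation at C2, which would open the β,γ-epoxy ketone with retention at C10, and also suppress transannular aldol closure.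

**Step 10**
Reactants: 12 bridged 1-hydroxy-2,3-dihydrofuran 8-ketone
Product: 13 furanone 8-ketone (3(2H)-furanone complete, 6,12-ether retained)
Conditions: MnO2, CH2Cl2, 23 °C
Reagents that add atoms: none
Why: Neutral MnO2 oxidation of the allylic alcohol next to the enol ether gives the vinylogous ester; no other oxidisable alcohol is present.

**Step 11**
Reactants: 13 furanone 8-ketone
Product: 14 8-alcohol with OH on the lower face (8R)
Conditions: NaBH4, MeOH–CH2Cl2, −78 °C
Reagents that add atoms: none
Why: Borohydride takes the isolated ketone, since the furanone carbonyl is a hindered vinylogous ester. C14 on C10 and C-11 on C7 both shield the lower face, so hydride should arrive from the upper face and set C8; the low temperature avoids C9 enolisation.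

**Step 12**
Reactants: 14 8-alcohol
Product: 15 8-isobutyrate
Conditions: (iPrCO)2O, DMAP (cat.), Et3N, CH2Cl2, 23 °C
Reagents that add atoms: isobutyric anhydride CC(C)C(=O)OC(=O)C(C)C
Why: DMAP-catalysed acylation of the only hydroxyl group, with retention at C8.

**Step 13**
Reactants: 15 8-isobutyrate
Product: 16 15-deoxy lactone (cis-fused α-methylene-γ-butyrolactone)
Conditions: CrO3, 3,5-dimethylpyrazole, CH2Cl2, −20 °C
Reagents that add atoms: chromium trioxide O=[Cr](=O)=O
Why: Allylic oxidation of a 3-methylenetetrahydrofuran to the α-methylene lactone, a known transformation. C12–H2 is α to oxygen and allylic to an isolated alkene, whereas C6–H and C15–H are allylic to the electron-poor dienone and are deactivated.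

**Step 14**
Reactants: 16 15-deoxy lactone
Product: 17 target, (4Z,6S,7R,8R,10R)-15-hydroxy furanoheliangolide 8-isobutyrate
Conditions: SeO2, 1,4-dioxane, 70 °C
Reagents that add atoms: selenium dioxide O=[Se]=O
Why: Riley oxidation of the trisubstituted C4=C5 alkene at the only CH-bearing substituent of its more substituted end (C15); the [2,3]-shift returns the double bond with its geometry unchanged, and the acrylate-type alkene is inert.

## Compound list

1 | (S)-(+)-carvone | CC1=CC[C@@H](CC1=O)C(C)=C | starting material
2 | (S)-10-hydroxycarvone | CC1=CC[C@@H](CC1=O)C(=C)CO | intermediate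
3 | 6,12-ether enone (cis-fused 3-methylenetetrahydrofuran) | CC1=C[C@@H]2OCC(=C)[C@@H]2CC1=O | intermediate
4 | 8-trimethylsilyloxy enone (OSiMe3 upper) | CC1=C[C@@H]2OCC(=C)[C@@H]2[C@@H](O[Si](C)(C)C)C1=O | intermediate
5 | allyl carbinol silyl ether (allyl upper, 3-OH lower) | CC1=C[C@@H]2OCC(=C)[C@@H]2[C@@H](O[Si](C)(C)C)[C@@]1(O)CC=C | intermediate
6 | 3-allyl-3,8-diol | CC1=C[C@@H]2OCC(=C)[C@@H]2[C@@H](O)[C@@]1(O)CC=C | intermediate
7 | 3-allyl-3-hydroxy-8-ketone | CC1=C[C@@H]2OCC(=C)[C@@H]2C(=O)[C@@]1(O)CC=C | intermediate
8 | 3-allyl-8-methallyl cis-3,8-diol | CC1=C[C@@H]2OCC(=C)[C@@H]2[C@@](O)(CC(C)=C)[C@@]1(O)CC=C | intermediate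
9 | cis-decalin-3,8-diol, C1=C10 alkene | CC1=C[C@@H]2OCC(=C)[C@@H]2[C@@]3(O)CC(C)=CC[C@@]13O | intermediate
10 | 1,10-epoxy cis-decalin-3,8-diol (epoxide cis to the hydroxyls) | CC1=C[C@@H]2OCC(=C)[C@@H]2[C@@]3(O)C[C@]4(C)O[C@@H]4C[C@@]13O | intermediate
11 | ten-membered 1,10-epoxy-3,8-diketone | C=C1CO[C@H]2/C=C(/C)C(=O)C[C@H]3O[C@@]3(C)CC(=O)[C@@H]12 | intermediate
12 | bridged 1-hydroxy-2,3-dihydrofuran 8-ketone | C=C1CO[C@H]2/C=C(/C)C3=C[C@@H](O)[C@@](C)(CC(=O)[C@@H]12)O3 | intermediate
13 | furanone 8-ketone | C=C1CO[C@H]2/C=C(/C)C3=CC(=O)[C@@](C)(CC(=O)[C@@H]12)O3 | intermediate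
14 | furanone 8-alcohol (8R) | C=C1CO[C@H]2/C=C(/C)C3=CC(=O)[C@@](C)(C[C@@H](O)[C@@H]12)O3 | intermediate
15 | furanone 8-isobutyrate, 6,12-ether | C=C1CO[C@H]2/C=C(/C)C3=CC(=O)[C@@](C)(C[C@@H](OC(=O)C(C)C)[C@@H]12)O3 | intermediate
16 | 15-deoxy lactone | C=C1C(=O)O[C@H]2/C=C(/C)C3=CC(=O)[C@@](C)(C[C@@H](OC(=O)C(C)C)[C@@H]12)O3 | intermediate
17 | target CNP0176924.5 | C=C1C(=O)O[C@H]2/C=C(/CO)C3=CC(=O)[C@@](C)(C[C@@H](OC(=O)C(C)C)[C@@H]12)O3 | target

## Step count and least certain steps

Total step count: 14. Longest linear sequence: 14 (fully linear from 1).

**Step 9 (key step).**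
- *What may go wrong.* After the fission the flexible diketone may close by transannular aldol reaction. Alternatively, enolisation at C2 may open the β,γ-epoxy ketone by elimination, which keeps the epoxide oxygen on C10 and so gives the wrong configuration there. Both processes compete with attack of the carbonyl oxygen.
- *Fallback.* It sets out from 9 and never breaks a C10–O bond. NBS in wet DMSO places the bromonium ion on the convex lower face and water on the tertiary C10 from the upper face, giving the bromohydrin F1. A Kornblum oxidation (AgBF4, DMSO, then Et3N) turns the secondary bromide into the decalin α-ketol F2. Pb(OAc)4 in an aprotic solvent cleaves only the glycol, and the resulting α′-hydroxy-1,3-diketone cyclodehydrates with a trace of acid. The route is rejoined at 13.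

**Step 2.**
- *What may go wrong.* Acetyl hypoiodite may add to the 1,1-disubstituted alkene, hydrogen may be abstracted at C8, or the delocalised radical may be captured at C4.
- *Fallback.* It sets out from 2 and replaces the radical relay by an ionic closure. Acetylation gives the acetate F3. Wohl–Ziegler γ-bromination of the enone (NBS, AIBN) gives the 6-bromide F4, with bromine on the less hindered upper face. K2CO3 in MeOH frees the alkoxide, which displaces bromide with inversion. The route is rejoined at 3.

**Step 8.**
- *What may go wrong.* Site selectivity may be poor, because the allylic 3-OH can direct the peracid to C4=C5. Facial selectivity may also be poor.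
- *Fallback.* It sets out from 9 and inverts the order of events. Pb(OAc)4 first gives the dienedione F5, in which C4=C5 has become an electron-poor enone. mCPBA then has only one nucleophilic trisubstituted alkene, which it attacks from the periphery of the ring. The route is rejoined at 11, which is treated with BF3·OEt2 as in step 9.

**Step 11.**
- *What may go wrong.* Facial selectivity on a medium-ring ketone may be poor. C9 enolisation may trigger a retro-oxa-Michael opening that scrambles C10.
- *Fallback.* It sets out from 13. If reduction favours the epimer, the 8-epi alcohol F6 is esterified with isobutyric acid under Mitsunobu conditions (PPh3, DIAD). This inverts C8 and rejoins the route at 15.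

**Step 13.**
- *What may go wrong.* Hydrogen may be abstracted at C6 instead, or the dienone may be oxidatively degraded.
- *Fallback.* It sets out from 15 and merges the last two steps. SeO2 with tBuOOH hydroxylates both allylic positions, C12 and C15, to the lactol F7. Ag2CO3 on Celite (Fétizon oxidation) then takes the lactol in preference to the alcohol. The route is rejoined at 17.

## Further compounds

F1 | step 9 | decalin bromohydrin (10-OH upper, 1-Br lower) | CC1=C[C@@H]2OCC(=C)[C@@H]2[C@@]3(O)C[C@@](C)(O)[C@H](Br)C[C@@]13O
F2 | step 9 | decalin α-ketol (C1 ketone, 10-OH upper) | CC1=C[C@@H]2OCC(=C)[C@@H]2[C@@]3(O)C[C@@](C)(O)C(=O)C[C@@]13O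
F3 | step 2 | (S)-10-acetoxycarvone | CC1=CC[C@@H](CC1=O)C(=C)COC(C)=O
F4 | step 2 | 6-bromo-10-acetoxycarvone (Br upper, trans to C-11) | CC1=C[C@@H](Br)[C@@H](CC1=O)C(=C)COC(C)=O
F5 | step 8 | ten-membered 3,8-dione with cis C1=C10 and cis C4=C5 | C=C1CO[C@H]2/C=C(/C)C(=O)C/C=C(/C)CC(=O)[C@@H]12
F6 | step 11 | 8-epi alcohol | C=C1CO[C@H]2/C=C(/C)C3=CC(=O)[C@@](C)(C[C@H](O)[C@@H]12)O3
F7 | step 13 | 12-lactol 15-alcohol (mixture at C12) | C=C1C(O)O[C@H]2/C=C(/CO)C3=CC(=O)[C@@](C)(C[C@@H](OC(=O)C(C)C)[C@@H]12)O3
A1 | alternative 1 | seco C6–C7 aldehyde–allyl bromide with furanone in place | O=C/C=C(/CO[Si](C)(C)C(C)(C)C)C1=CC(=O)[C@@](C)(C[C@@H](OC(=O)C(C)C)/C=C(\CBr)C(=O)OC)O1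
A2 | alternative 2 | seco C4=C5 diene for ring-closing metathesis | C=C[C@@H]1OC(=O)C(=C)[C@@H]1[C@H](OC(=O)C(C)C)C[C@@]1(C)OC(=CC1=O)C(=C)CO
A3 | alternative 3 | 3-vinyl-8-propynyl cis-3,8-diol | CC1=C[C@@H]2OCC(=C)[C@@H]2[C@@](O)(C#CC)[C@@]1(O)C=C
A4 | alternative 3 | cyclodecadienedione from the oxy-Cope rearrangement | C=C1CO[C@H]2/C=C(/C)C(=O)CC/C(C)=C/C(=O)[C@@H]12
A5 | alternative 3 | dihydrofuran-tied oxy-Cope substrate | CC1=C[C@@H]2OCC(=C)[C@@H]2[C@@]3(O)C=C(C)O[C@@]13C=C
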